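**Plan**

1. Retrosynthesis cuts the O–SO3H bond first, then the aryl–CH2 bond of the propyl chain at C5 (back to a C5 bromide and an alkylborane), and reads the CH2OH on C3 as a reduced methyl ester.
2. In the dihydrobenzofuran (O1, C2, C3, C3a, C7a), C3 is bonded to C2, to ring-A carbon C3a and to a one-carbon arm. That is the pattern left when the ring-A carbon of a chroman-4-one moves from the carbonyl carbon to the neighbouring CH2, so cutting C3–C3a gives a (2S)-2-arylchroman-4-one.
3. The chromanone is cut at C2–aryl (arylboronic acid plus chromone), and the chromone at O1–C2 and C2–C3 (2-hydroxyacetophenone plus a formyl equivalent).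
4. Forward: rings A and B are bought, the pyranone ring is closed, ring B is attached at C2, the pyranone is contracted to the dihydrofuran, and only then is the chain coupled on, sulfated and the protecting groups removed.
5. C2 comes from a chiral pyridine-oxazoline palladium catalyst; C3 is set trans to it by C2 during the ring contraction, and no later step touches either centre.

Key step: step 5

Remark: the target is drawn as the hydrogen sulfate; the sulfated compounds would be handled as sodium salts and the acid form released by cold ion exchange, and their SMILES are given in the acid form.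
Remark: the brominated hydroxyacetophenone used in step 3 is taken to be a catalogue compound.

**Route**

Step 1
Reactants: 1 4-hydroxy-3-methoxyphenylboronic acid pinacol ester
Product: 2 2-methoxy-4-(4,4,5,5-tetramethyl-1,3,2-dioxaborolan-2-yl)phenyl methanesulfonate
Conditions: MsCl, Et3N, CH2Cl2, 0 °C to rt
Reagents that add atoms: methanesulfonyl chloride, CS(=O)(=O)Cl
Why: O-sulfonylation of a phenol with a sulfonyl chloride and an amine base is routine and leaves the boronate untouched, and the mesylate is chosen because it makes ring B electron-poor and should survive acid, trivalent iodine, hydride and palladium catalysis.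

Step 2
Reactants: 2 2-methoxy-4-(4,4,5,5-tetramethyl-1,3,2-dioxaborolan-2-yl)phenyl methanesulfonate
Product: 3 [3-methoxy-4-(methylsulfonyloxy)phenyl]boronic acid
Conditions: NaIO4, NH4OAc, acetone/H2O, rt
Reagents that add atoms: water, O
Why: Periodate cleaves the pinacol released in the hydrolysis equilibrium (standard oxidative deprotection of pinacol boronates), which should give the free boronic acid that transmetalates readily to cationic palladium, the aryl mesylate being inert to periodate.

Step 3
Reactants: 4 1-(5-bromo-2-hydroxy-3-methoxyphenyl)ethanone; 5 N,N-dimethylformamide dimethyl acetal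
Product: 7 6-bromo-8-methoxy-4H-chromen-4-one, via enaminone 6 (not isolated)
Conditions: 5 (1.5 equiv), toluene, 100 °C; evaporate; then conc. HCl, CH2Cl2, 40 °C
Reagents that add atoms: none
Why: Condensation of the acetyl CH3 with the amide acetal gives the enaminone, and acid then drives conjugate addition of the phenol OH with loss of dimethylamine (enaminone route to 3-unsubstituted chromones).

Step 4
Reactants: 7 6-bromo-8-methoxy-4H-chromen-4-one; 3 [3-methoxy-4-(methylsulfonyloxy)phenyl]boronic acid
Product: 8 (2S)-6-bromo-8-methoxy-2-[3-methoxy-4-(methylsulfonyloxy)phenyl]-2,3-dihydro-4H-chromen-4-one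
Conditions: Pd(OCOCF3)2 (5 mol %), (R)-4-tert-butyl-2-(pyridin-2-yl)-4,5-dihydrooxazole (6 mol %), NH4PF6 (30 mol %), H2O (5 equiv), ClCH2CH2Cl, 60 °C, air
Reagents that add atoms: none
Why: Asymmetric conjugate addition of arylboronic acids to chromones under divalent palladium/pyridine-oxazoline catalysis is an established entry to 2-arylchromanones and leaves the aryl bromide alone, and C2 is set by the ligand tert-butyl group directing aryl transfer to one face of C2=C3; the R ligand is chosen because the facial model for 3-substituted cyclohexenones, carried over to the chromone, predicts 2S, a sense to be confirmed on the first batch.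

Step 5
Reactants: 8 (2S)-6-bromo-8-methoxy-2-[3-methoxy-4-(methylsulfonyloxy)phenyl]-2,3-dihydro-4H-chromen-4-one
Product: 11 methyl (2S,3S)-5-bromo-7-methoxy-2-[3-methoxy-4-(methylsulfonyloxy)phenyl]-2,3-dihydro-1-benzofuran-3-carboxylate, via methyl enol ether 9 (not isolated), via iodanyl ketal 10 (not isolated)
Conditions: PhI(OH)OTs (1.2 equiv), HC(OMe)3, conc. H2SO4 (cat.), 0 °C to rt
Reagents that add atoms: trimethyl orthoformate, COC(OC)OC
Why: Acid and orthoformate convert the ketone into enol ether 9, whose C3 attacks the trivalent iodine of PhI(OH)OTs on the face anti to the C2 aryl group while methanol caps C4, giving ketal 10 with the C3–I bond equatorial and antiperiplanar to the C4–C4a ring bond. Departure of iodobenzene is then assisted by the shift of ring-A carbon C4a from C4 to C3 with inversion, and the dimethoxycarbenium ion left at the former carbonyl carbon collapses to the methyl ester. The closest known reaction type is the oxidative ring contraction of flavanones to methyl trans-2-aryl-2,3-dihydrobenzofuran-3-carboxylates with trivalent iodine reagents or Tl(NO3)3 in trimethyl orthoformate, a 1,2-aryl shift of semipinacol type. The O1–C2–C3–C3a–C7a ring is not closed by a cyclisation; it arises by contraction of the pyranone when the C3–C3a bond forms in the 1,2-shift. The new C3 centre is under substrate control from C2, since anti delivery of iodine followed by invertive migration should place CO2CH3 trans to the aryl group, which is also the more stable arrangement at this epimerisable position, while C2 itself takes no part. The step needs ring-A migration (C4 to C3) to beat ring-B migration (C2 to C3, leading to the isoflavone), elimination to the flavone and acid-induced opening to the chalcone; the mesylate makes ring B a poor migrating group, the ring oxygen ortho to C4a and the oxygen-stabilised cation at C4 favour the ring-A shift, and the anhydrous ketalising medium suppresses the other paths.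

Step 6
Reactants: 11 methyl (2S,3S)-5-bromo-7-methoxy-2-[3-methoxy-4-(methylsulfonyloxy)phenyl]-2,3-dihydro-1-benzofuran-3-carboxylate
Product: 12 [(2S,3R)-5-bromo-7-methoxy-2-[3-methoxy-4-(methylsulfonyloxy)phenyl]-2,3-dihydro-1-benzofuran-3-yl]methanol
Conditions: i-Bu2AlH (2.5 equiv), CH2Cl2, −78 to 0 °C; aq. potassium sodium tartrate (KNaC4H4O6)
Reagents that add atoms: none
Why: Aluminium hydride reduction of an ester to the primary alcohol at low temperature is non-basic, so enolisation and β-elimination of the ring oxygen are avoided, the aryl bromide and aryl mesylate should be untouched and both centres are kept (the C3 descriptor changes only through priorities).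

Step 7
Reactants: 12 [(2S,3R)-5-bromo-7-methoxy-2-[3-methoxy-4-(methylsulfonyloxy)phenyl]-2,3-dihydro-1-benzofuran-3-yl]methanol
Product: 13 [(2S,3R)-5-bromo-7-methoxy-2-[3-methoxy-4-(methylsulfonyloxy)phenyl]-2,3-dihydro-1-benzofuran-3-yl]methyl 2,2-dimethylpropanoate
Conditions: PivCl, pyridine, DMAP (cat.), CH2Cl2, 0 °C to rt
Reagents that add atoms: pivaloyl chloride, CC(C)(C)C(=O)Cl
Why: DMAP-catalysed acylation of a primary alcohol; the pivalate should withstand the aqueous base of the cross-coupling and the acid of the desilylation and leaves in the last step together with the mesylate.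

Step 8
Reactants: 13 [(2S,3R)-5-bromo-7-methoxy-2-[3-methoxy-4-(methylsulfonyloxy)phenyl]-2,3-dihydro-1-benzofuran-3-yl]methyl 2,2-dimethylpropanoate; 14 allyloxy(tert-butyl)dimethylsilane
Product: 16 [(2S,3R)-5-[3-(tert-butyldimethylsilyloxy)propyl]-7-methoxy-2-[3-methoxy-4-(methylsulfonyloxy)phenyl]-2,3-dihydro-1-benzofuran-3-yl]methyl 2,2-dimethylpropanoate, via alkylborane 15 (not isolated)
Conditions: 14, 9-borabicyclo[3.3.1]nonane (0.5 M in THF), 0 °C to rt; then 13, PdCl2(dppf) (5 mol %; dppf = 1,1'-bis(diphenylphosphino)ferrocene), aq. K3PO4 (3 M), DMF, 60 °C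
Reagents that add atoms: none
Why: Anti-Markovnikov hydroboration of the terminal alkene followed by B-alkyl Suzuki–Miyaura coupling with the aryl bromide under zerovalent palladium catalysis forms the aryl–CH2 bond, and an aryl mesylate does not undergo oxidative addition with this catalyst at 60 °C.

Step 9
Reactants: 16 [(2S,3R)-5-[3-(tert-butyldimethylsilyloxy)propyl]-7-methoxy-2-[3-methoxy-4-(methylsulfonyloxy)phenyl]-2,3-dihydro-1-benzofuran-3-yl]methyl 2,2-dimethylpropanoate
Product: 17 [(2S,3R)-5-(3-hydroxypropyl)-7-methoxy-2-[3-methoxy-4-(methylsulfonyloxy)phenyl]-2,3-dihydro-1-benzofuran-3-yl]methyl 2,2-dimethylpropanoate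
Conditions: (±)-camphor-10-sulfonic acid (10 mol %), MeOH/CH2Cl2, 0 °C to rt
Reagents that add atoms: none
Why: Acid-catalysed methanolysis removes a primary silyl ether selectively, while the pivalate, the aryl mesylate and the benzylic ring ether (deactivated by the mesylated ring B) should be stable to catalytic acid in methanol.

Step 10
Reactants: 17 [(2S,3R)-5-(3-hydroxypropyl)-7-methoxy-2-[3-methoxy-4-(methylsulfonyloxy)phenyl]-2,3-dihydro-1-benzofuran-3-yl]methyl 2,2-dimethylpropanoate
Product: 18 [(2S,3R)-7-methoxy-2-[3-methoxy-4-(methylsulfonyloxy)phenyl]-5-[3-(sulfooxy)propyl]-2,3-dihydro-1-benzofuran-3-yl]methyl 2,2-dimethylpropanoate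
Conditions: SO3·pyridine (3 equiv), pyridine, rt; then aq. NaHCO3
Reagents that add atoms: sulfur trioxide–pyridine complex, [O-]S(=O)(=O)[n+]1ccccc1
Why: O-sulfation of a primary alcohol with an amine–SO3 complex, the chain hydroxyl being the only free OH in the molecule.

Step 11
Reactants: 18 [(2S,3R)-7-methoxy-2-[3-methoxy-4-(methylsulfonyloxy)phenyl]-5-[3-(sulfooxy)propyl]-2,3-dihydro-1-benzofuran-3-yl]methyl 2,2-dimethylpropanoate
Product: 19 3-[(2S,3R)-2-(4-hydroxy-3-methoxyphenyl)-3-(hydroxymethyl)-7-methoxy-2,3-dihydro-1-benzofuran-5-yl]propyl hydrogen sulfate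
Conditions: NaOH (2 M aq.), MeOH, 50 °C; then H+-form sulfonic acid resin, 0 °C
Reagents that add atoms: none
Why: Hydroxide cleaves the pivalate by acyl substitution and the aryl mesylate at sulfur (saponification), whereas a monoalkyl sulfate anion is inert to alkali at this temperature and C3 no longer bears an acidifying group, so the configuration should be retained.

**Compound list**

1 | 4-hydroxy-3-methoxyphenylboronic acid pinacol ester | COc1cc(B2OC(C)(C)C(C)(C)O2)ccc1O | starting material
2 | 2-methoxy-4-(4,4,5,5-tetramethyl-1,3,2-dioxaborolan-2-yl)phenyl methanesulfonate | COc1cc(B2OC(C)(C)C(C)(C)O2)ccc1OS(C)(=O)=O | intermediate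
3 | [3-methoxy-4-(methylsulfonyloxy)phenyl]boronic acid | COc1cc(B(O)O)ccc1OS(C)(=O)=O | intermediate
4 | 1-(5-bromo-2-hydroxy-3-methoxyphenyl)ethanone | CC(=O)c1cc(Br)cc(OC)c1O | starting material
5 | N,N-dimethylformamide dimethyl acetal | COC(OC)N(C)C | starting material
6 | (E)-1-(5-bromo-2-hydroxy-3-methoxyphenyl)-3-(dimethylamino)prop-2-en-1-one | CN(C)/C=C/C(=O)c1cc(Br)cc(OC)c1O | intermediate (not isolated)
7 | 6-bromo-8-methoxy-4H-chromen-4-one | COc1cc(Br)cc2c(=O)ccoc12 | intermediate
8 | (2S)-6-bromo-8-methoxy-2-[3-methoxy-4-(methylsulfonyloxy)phenyl]-2,3-dihydro-4H-chromen-4-one | COc1cc([C@H]2Oc3c(OC)cc(Br)cc3C(=O)C2)ccc1OS(C)(=O)=O | intermediate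
9 | (2S)-6-bromo-4,8-dimethoxy-2-[3-methoxy-4-(methylsulfonyloxy)phenyl]-2H-chromene | COc1cc([C@H]2Oc3c(OC)cc(Br)cc3C(OC)=C2)ccc1OS(C)(=O)=O | intermediate (not isolated)
10 | (2R,3R)-6-bromo-4,4,8-trimethoxy-2-[3-methoxy-4-(methylsulfonyloxy)phenyl]-3-[phenyl(tosyloxy)-λ3-iodanyl]chromane; iodine trans to the aryl group, C2 unchanged in space (its descriptor changes because C3 now outranks the aryl carbon) | COc1cc([C@H]2Oc3c(OC)cc(Br)cc3C(OC)(OC)[C@@H]2I(c4ccccc4)OS(=O)(=O)c4ccc(C)cc4)ccc1OS(C)(=O)=O | intermediate (not isolated)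
11 | methyl (2S,3S)-5-bromo-7-methoxy-2-[3-methoxy-4-(methylsulfonyloxy)phenyl]-2,3-dihydro-1-benzofuran-3-carboxylate (trans) | COc1cc([C@H]2Oc3c(OC)cc(Br)cc3[C@@H]2C(=O)OC)ccc1OS(C)(=O)=O | intermediate
12 | [(2S,3R)-5-bromo-7-methoxy-2-[3-methoxy-4-(methylsulfonyloxy)phenyl]-2,3-dihydro-1-benzofuran-3-yl]methanol | COc1cc([C@H]2Oc3c(OC)cc(Br)cc3[C@@H]2CO)ccc1OS(C)(=O)=O | intermediate
13 | [(2S,3R)-5-bromo-7-methoxy-2-[3-methoxy-4-(methylsulfonyloxy)phenyl]-2,3-dihydro-1-benzofuran-3-yl]methyl 2,2-dimethylpropanoate | COc1cc([C@H]2Oc3c(OC)cc(Br)cc3[C@@H]2COC(=O)C(C)(C)C)ccc1OS(C)(=O)=O | intermediate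
14 | allyloxy(tert-butyl)dimethylsilane | C=CCO[Si](C)(C)C(C)(C)C | starting material
15 | 9-[3-(tert-butyldimethylsilyloxy)propyl]-9-borabicyclo[3.3.1]nonane | CC(C)(C)[Si](C)(C)OCCCB1C2CCCC1CCC2 | intermediate (not isolated)
16 | [(2S,3R)-5-[3-(tert-butyldimethylsilyloxy)propyl]-7-methoxy-2-[3-methoxy-4-(methylsulfonyloxy)phenyl]-2,3-dihydro-1-benzofuran-3-yl]methyl 2,2-dimethylpropanoate | COc1cc([C@H]2Oc3c(OC)cc(CCCO[Si](C)(C)C(C)(C)C)cc3[C@@H]2COC(=O)C(C)(C)C)ccc1OS(C)(=O)=O | intermediate
17 | [(2S,3R)-5-(3-hydroxypropyl)-7-methoxy-2-[3-methoxy-4-(methylsulfonyloxy)phenyl]-2,3-dihydro-1-benzofuran-3-yl]methyl 2,2-dimethylpropanoate | COc1cc([C@H]2Oc3c(OC)cc(CCCO)cc3[C@@H]2COC(=O)C(C)(C)C)ccc1OS(C)(=O)=O | intermediate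
18 | [(2S,3R)-7-methoxy-2-[3-methoxy-4-(methylsulfonyloxy)phenyl]-5-[3-(sulfooxy)propyl]-2,3-dihydro-1-benzofuran-3-yl]methyl 2,2-dimethylpropanoate | COc1cc([C@H]2Oc3c(OC)cc(CCCOS(=O)(=O)O)cc3[C@@H]2COC(=O)C(C)(C)C)ccc1OS(C)(=O)=O | intermediate
19 | 3-[(2S,3R)-2-(4-hydroxy-3-methoxyphenyl)-3-(hydroxymethyl)-7-methoxy-2,3-dihydro-1-benzofuran-5-yl]propyl hydrogen sulfate | COc1cc([C@H]2Oc3c(OC)cc(CCCOS(=O)(=O)O)cc3[C@@H]2CO)ccc1O | target

**Count**

Total steps: 11. Longest linear sequence: 10 steps (steps 1, 2 and 4 to 11, from compound 1); the chromone branch (step 3) joins at step 4.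

**Steps most likely to fail**

Step 5. Ring B may migrate from C2 to C3, iodobenzene may be lost by elimination to the flavone, or acid may open the ring and erode C2. The fallback makes the same C3–C3a bond by a Wolff ring contraction, setting out from 8 and returning at 11. Ketone 8 would be nitrosated at C3 under acid (isoamyl nitrite, HCl, THF, 0 °C) to (2R)-6-bromo-3-(hydroxyimino)-8-methoxy-2-[3-methoxy-4-(methylsulfonyloxy)phenyl]chroman-4-one F1, in which C2 is spatially unchanged. Chloramine (aq. NH3/NaOCl, NaOH, 0 °C; Forster reaction) should convert the oxime into (2R)-6-bromo-3-diazo-8-methoxy-2-[3-methoxy-4-(methylsulfonyloxy)phenyl]chroman-4-one F2. Irradiation in methanol near 350 nm would expel dinitrogen while ring-A carbon C4a migrates to C3, giving (2R)-5-bromo-7-methoxy-2-[3-methoxy-4-(methylsulfonyloxy)phenyl]-3-(oxomethylidene)-2,3-dihydro-1-benzofuran F3, a ketene that methanol traps as the methyl ester. Part of this is expected as the cis epimer, methyl (2S,3R)-5-bromo-7-methoxy-2-[3-methoxy-4-(methylsulfonyloxy)phenyl]-2,3-dihydro-1-benzofuran-3-carboxylate F4, which catalytic NaOCH3 in methanol at rt should equilibrate to trans ester 11. Only the acyl substituent can migrate in this rearrangement, so the isoflavone path is closed.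

Step 4. Transmetalation of the electron-poor boronic acid may be slow against protodeboronation, or facial selectivity may be low with the 8-methoxy-substituted chromone. The fallback builds the chromanone by condensation and resolves it, setting out from 4 and returning at 8. Vanillin would be mesylated (MsCl, Et3N) to 3-methoxy-4-(methylsulfonyloxy)benzaldehyde F5. Amine-catalysed Claisen–Schmidt condensation of 4 with the aldehyde (pyrrolidine, EtOH, 60 °C) should give (E)-1-(5-bromo-2-hydroxy-3-methoxyphenyl)-3-[3-methoxy-4-(methylsulfonyloxy)phenyl]prop-2-en-1-one F6. Oxa-Michael closure (NaOAc, EtOH, reflux) would give racemic 6-bromo-8-methoxy-2-[3-methoxy-4-(methylsulfonyloxy)phenyl]chroman-4-one F7. Kinetic resolution by asymmetric transfer hydrogenation (RuCl(p-cymene)(TsDPEN), HCO2H/Et3N, rt, stopped near half conversion) follows, with the catalyst antipode chosen so that the 2R ketone is reduced. That gives (2R,4R)-6-bromo-8-methoxy-2-[3-methoxy-4-(methylsulfonyloxy)phenyl]chroman-4-ol F8, from which unreacted (2S)-ketone 8 is separated by chromatography.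

Step 11. The hindered pivalate and the aryl mesylate may cleave incompletely at temperatures low enough to spare the sulfate, and the freed phenoxide may open the benzylic ring ether through a quinone methide and epimerise C2. The fallback moves the forcing hydrolysis ahead of the sulfation, setting out from 16 and returning at 19. Treatment of 16 with NaOH in MeOH at 50 °C would give 4-[(2S,3R)-5-[3-(tert-butyldimethylsilyloxy)propyl]-3-(hydroxymethyl)-7-methoxy-2,3-dihydro-1-benzofuran-2-yl]-2-methoxyphenol F9, which is lipophilic and easy to purify. Acetylation (Ac2O, pyridine) should give [(2S,3R)-2-(4-acetoxy-3-methoxyphenyl)-5-[3-(tert-butyldimethylsilyloxy)propyl]-7-methoxy-2,3-dihydro-1-benzofuran-3-yl]methyl acetate F10. Desilylation with HF·pyridine in THF would give [(2S,3R)-2-(4-acetoxy-3-methoxyphenyl)-5-(3-hydroxypropyl)-7-methoxy-2,3-dihydro-1-benzofuran-3-yl]methyl acetate F11. Sulfation with SO3·pyridine would give [(2S,3R)-2-(4-acetoxy-3-methoxyphenyl)-7-methoxy-5-[3-(sulfooxy)propyl]-2,3-dihydro-1-benzofuran-3-yl]methyl acetate F12. Both acetates should then leave with K2CO3 in MeOH at rt to give 19.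

**Further compounds**

F1 | step 5 | (2R)-6-bromo-3-(hydroxyimino)-8-methoxy-2-[3-methoxy-4-(methylsulfonyloxy)phenyl]chroman-4-one | COc1cc([C@H]2Oc3c(OC)cc(Br)cc3C(=O)C2=NO)ccc1OS(C)(=O)=O
F2 | step 5 | (2R)-6-bromo-3-diazo-8-methoxy-2-[3-methoxy-4-(methylsulfonyloxy)phenyl]chroman-4-one | COc1cc([C@H]2Oc3c(OC)cc(Br)cc3C(=O)C2=[N+]=[N-])ccc1OS(C)(=O)=O
F3 | step 5 | (2R)-5-bromo-7-methoxy-2-[3-methoxy-4-(methylsulfonyloxy)phenyl]-3-(oxomethylidene)-2,3-dihydro-1-benzofuran | COc1cc([C@H]2Oc3c(OC)cc(Br)cc3C2=C=O)ccc1OS(C)(=O)=O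
F4 | step 5 | methyl (2S,3R)-5-bromo-7-methoxy-2-[3-methoxy-4-(methylsulfonyloxy)phenyl]-2,3-dihydro-1-benzofuran-3-carboxylate (cis) | COc1cc([C@H]2Oc3c(OC)cc(Br)cc3[C@H]2C(=O)OC)ccc1OS(C)(=O)=O
F5 | step 4 | 3-methoxy-4-(methylsulfonyloxy)benzaldehyde | COc1cc(C=O)ccc1OS(C)(=O)=O
F6 | step 4 | (E)-1-(5-bromo-2-hydroxy-3-methoxyphenyl)-3-[3-methoxy-4-(methylsulfonyloxy)phenyl]prop-2-en-1-one | COc1cc(/C=C/C(=O)c2cc(Br)cc(OC)c2O)ccc1OS(C)(=O)=O
F7 | step 4 | racemic 6-bromo-8-methoxy-2-[3-methoxy-4-(methylsulfonyloxy)phenyl]chroman-4-one | COc1cc(C2Oc3c(OC)cc(Br)cc3C(=O)C2)ccc1OS(C)(=O)=O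
F8 | step 4 | (2R,4R)-6-bromo-8-methoxy-2-[3-methoxy-4-(methylsulfonyloxy)phenyl]chroman-4-ol (cis) | COc1cc([C@@H]2Oc3c(OC)cc(Br)cc3[C@H](O)C2)ccc1OS(C)(=O)=O
F9 | step 11 | 4-[(2S,3R)-5-[3-(tert-butyldimethylsilyloxy)propyl]-3-(hydroxymethyl)-7-methoxy-2,3-dihydro-1-benzofuran-2-yl]-2-methoxyphenol | COc1cc([C@H]2Oc3c(OC)cc(CCCO[Si](C)(C)C(C)(C)C)cc3[C@@H]2CO)ccc1O
F10 | step 11 | [(2S,3R)-2-(4-acetoxy-3-methoxyphenyl)-5-[3-(tert-butyldimethylsilyloxy)propyl]-7-methoxy-2,3-dihydro-1-benzofuran-3-yl]methyl acetate | COc1cc([C@H]2Oc3c(OC)cc(CCCO[Si](C)(C)C(C)(C)C)cc3[C@@H]2COC(C)=O)ccc1OC(C)=O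
F11 | step 11 | [(2S,3R)-2-(4-acetoxy-3-methoxyphenyl)-5-(3-hydroxypropyl)-7-methoxy-2,3-dihydro-1-benzofuran-3-yl]methyl acetate | COc1cc([C@H]2Oc3c(OC)cc(CCCO)cc3[C@@H]2COC(C)=O)ccc1OC(C)=O
F12 | step 11 | [(2S,3R)-2-(4-acetoxy-3-methoxyphenyl)-7-methoxy-5-[3-(sulfooxy)propyl]-2,3-dihydro-1-benzofuran-3-yl]methyl acetate | COc1cc([C@H]2Oc3c(OC)cc(CCCOS(=O)(=O)O)cc3[C@@H]2COC(C)=O)ccc1OC(C)=O
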